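A closed, stirred, isothermal vessel holds free monomer M, initiator, transfer agent T and impurity. Initiator starts chains, each living end adds free monomer, and transfer agent kills it.

| flask | free monomer | transfer agent | initiator | impurity | remark | time |
|---|---|---|---|---|---|---|
| north | 0.17 M | 7.5 mM | 2.1 mM | 1 mM | run made earlier |  |
| south-east | 0.38 M | 7.5 mM | 2.1 mM | 1 mM | run made earlier |  |
| east | 0.25 M | 3.8 mM | 2.1 mM | 1 mM | run made earlier |  |
| noon | 0.25 M | 7.50 mM | 2.1 mM | 1.0 mM |  | 4.0 h |
| dawn | 0.25 M | 7.50 mM | 2.1 mM | 1.0 mM |  | 6.0 h |

| run | time / h | monomer in chains / % | free monomer / % |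
|---|---|---|---|
| north | 0.167 | 1.5 | 100.1 |
| north | 0.500 | 2.1 | 97.2 |
| north | 0.833 | 3.7 | 96.7 |
| north | 1.33 | 7.3 | 93.5 |
| north | 2.00 | 8.1 | 89.7 |
| north | 2.50 | 9.7 | 90.0 |
| south-east | 0.417 | 4.0 | 96.9 |
| south-east | 0.833 | 7.1 | 93.3 |
| south-east | 1.33 | 11.8 | 89.7 |
| south-east | 1.50 | 10.0 | 90.8 |
| south-east | 2.00 | 10.4 | 89.2 |
| south-east | 2.50 | 7.8 | 90.4 |
| east | 0.200 | 0.5 | 97.2 |
| east | 0.333 | 2.2 | 96.7 |
| east | 0.667 | 5.7 | 94.1 |
| east | 1.33 | 12.7 | 88.5 |
| east | 2.50 | 14.9 | 84.9 |

(standard deviation of a reading: 1 percentage point)

- the average divides the monomer in chains by the number of chains begun, living and dead together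
- candidate steps: free monomer + initiator -> living end + monomer in chains; living end + transfer agent -> dead chain; free monomer + living end -> monomer in chains + living end; initiator + impurity -> spent initiator
- the earlier runs do not show the number of chains; that part of a forecast is a guess

- which of the two ends with the longer chains by the average number of monomer units in a chain (chains begun, living or dead) ("neither" if they lie within 10%) (noon / dawn / neither)
- average number of monomer units in a chain (chains begun, living or dead) at the end, noon
- average number of monomer units in a chain (chains begun, living or dead) at the end, dawn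

I divide one rate by the other. Growth goes as living end times M, death as living end times T, so the living end and time both drop out, and a chain's length, the kinetic chain length, goes as M/T. Summed over a fixed number of chains begun, c, and with M and T near their charges, the final fraction of monomer in chains therefore goes as c/T, and M leaves it as well.

North's last reading gives 0.727 mM for that fraction times T, and the mean of south-east's readings from 1.33 h on gives 0.750 mM. I keep their mean, 0.739 mM, as s, the plateau product: final fraction times transfer agent charged. East, still climbing from 12.7% to 14.9%, reads 0.566 mM, lower, so I treat it as a floor.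

For noon, s gives a fraction of 9.85%, which is 24.6 mM of monomer in chains. South-east's readings do not climb from 1.33 h to 2.50 h, and noon runs longer than that, so I expect dawn, with the same charge, to match noon.

If each impurity takes one initiator, c is 1.10 mM, and the length is 22.4. That c is the weak link, since the runs do not show it. Reforged, I bracket c between 1.10 mM and 2.1 mM, which brackets my length between 11.7 and 22.4. I commit to the top of that range.

The forecast says neither, with 24.5 and 25, above mine, and of its count it says “This chain count is a guess.”

Noon and dawn give neither: 21.4 and 21.4.

free monomer + initiator → living end + monomer in chains (k = 0.154 M⁻¹ min⁻¹); living end + transfer agent → dead chain (kL = 4.44 M⁻¹ min⁻¹); free monomer + living end → monomer in chains + living end, rate k3*[living end]*[free monomer] (k = 2.64 M⁻¹ min⁻¹); initiator + impurity → spent initiator (k = 92.2 M⁻¹ min⁻¹) Noon holds 0.00116 M of dead chain at 4.00 h, above my 1.10 mM. Set in place of c, it turns s into a length of 21.3. The neighbour of noon charged with 0.030 M of transfer agent gets a fraction of 2.46% from s, and it stands at 2.78% monomer in chains.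

(The earlier runs and the new flask stem from a simulated flask with constants of no real substance, and the scatter is random.)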